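**Plan**

- Ring A carries the carboxyl at C1, oxygen at C2 and C4 and carbon substituents at C3, C5 and C6. This 1-carboxy-2,4-dioxy-6-alkyl pattern is that of a tetraketide folded with retention of its carboxyl, so the retrosynthesis cuts ring bond C1–C6 of ring A (aldol retron) and opens the arene to a linear 3,5,7-trioxononanoate whose C4 and C6 already carry the two prenyl groups (chain C2–C7 = ring C1–C6).
- Before this cut, the C2 methyl ether is taken back to the chelated phenol. The acid, the C4 phenol and the ring B phenol are all masked as allyl derivatives, so one palladium deallylation ends the synthesis without saponifying a 2,6-disubstituted benzoate and without acid near the ortho-prenyl phenol.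
- The chain is cut at C6–C7 and C4–C5 (acylation of a trianion and of a dianion by N-methoxy-N-methylamides) and at the bond from C4 to its prenyl CH2 (γ-alkylation of allyl acetoacetate). The C6 prenyl arrives inside 5-methylhex-4-enoic acid, so no prenyl group is ever attached to an arene.
- Forward order: C4 prenylation, C4–C5 acylation, C6–C7 acylation with the ring B fragment, closure of ring A (the only ring formed; ring B is bought), 4-O-allylation, 2-O-methylation, global deallylation.
- Stereochemistry: the target has no stereocentre and no alkene geometry. The two CH centres of the open chain are made as mixtures and disappear on aromatisation.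

Key step: step 7

Remark: 5-methylhex-4-enoic acid is assumed to be a catalogue compound; all polyanions of the allyl esters are held at or below 0 °C.

**Route**

Step 1
Reactants: 1 allyl acetoacetate (prop-2-enyl 3-oxobutanoate); 2 prenyl bromide (1-bromo-3-methylbut-2-ene)
Product: 4 allyl 7-methyl-3-oxooct-6-enoate, via dilithium dianion of allyl acetoacetate 3 (not isolated)
Conditions: LiN(i-Pr)2 (2.1 equiv), THF, –78 → 0 °C; 2 (1.0 equiv), 0 °C; then cold 1 M HCl
Reagents that add atoms: none
Why: γ-Alkylation of an acetoacetate dianion, in which the terminal carbanion of 3 is the most basic site and displaces the allylic bromide by SN2 at C4 only, while the low temperature keeps the ester-enolate Carroll rearrangement of the allyl ester from starting.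

Step 2
Reactants: 5 5-methylhex-4-enoic acid
Product: 7 N-methoxy-N,5-dimethylhex-4-enamide, via 1-(5-methylhex-4-enoyl)imidazole 6 (not isolated)
Conditions: CDI (1.1 equiv), CH2Cl2, rt; then MeNH(OMe)·HCl (1.2 equiv), rt
Reagents that add atoms: N,O-dimethylhydroxylamine hydrochloride, CNOC.Cl
Why: Amide coupling through the acyl imidazolide (carbonyldiimidazole activation) is a standard entry to N-methoxy-N-methylamides (Weinreb amides) and leaves the trisubstituted alkene untouched.

Step 3
Reactants: 4 allyl 7-methyl-3-oxooct-6-enoate; 7 N-methoxy-N,5-dimethylhex-4-enamide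
Product: 10 allyl 9-methyl-4-(3-methylbut-2-enyl)-3,5-dioxodec-8-enoate, via dilithium dianion of the prenylated keto ester 8 (not isolated), via dilithium tetrahedral hemiaminal adduct 9 (not isolated)
Conditions: 4 (1.3 equiv), LiN(i-Pr)2 (2.7 equiv), THF, –78 → 0 °C; 7 (1.0 equiv), –78 → 0 °C; then cold 1 M HCl
Reagents that add atoms: none
Why: Claisen-type C-acylation of a β-keto ester dianion at its γ-carbon by a Weinreb amide (Weinreb ketone synthesis), in which the chelated adduct 9 persists until the acid quench so that a single acyl group is transferred and the diketo ester never meets the dianion; the C4 centre forms racemic and is erased in step 7.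

Step 4
Reactants: 11 3-(4-hydroxyphenyl)propanoic acid
Product: 12 allyl 3-[4-(allyloxy)phenyl]propanoate
Conditions: allyl bromide (2.4 equiv), K2CO3 (3 equiv), DMF, rt → 50 °C
Reagents that add atoms: allyl bromide, C=CCBr
Why: Williamson etherification of the phenoxide and SN2 esterification of the carboxylate by allyl bromide run together under K2CO3 in DMF.

Step 5
Reactants: 12 allyl 3-[4-(allyloxy)phenyl]propanoate
Product: 13 3-[4-(allyloxy)phenyl]-N-methoxy-N-methylpropanamide
Conditions: MeNH(OMe)·HCl (1.5 equiv), i-PrMgCl (3.0 equiv), THF, –20 → 0 °C; then 1 M HCl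
Reagents that add atoms: N,O-dimethylhydroxylamine hydrochloride, CNOC.Cl
Why: Aminolysis of an ester by the chloromagnesium amide of N,O-dimethylhydroxylamine is a known one-step ester-to-Weinreb-amide conversion, the magnesium chelate of the product resists further attack and the aryl allyl ether is inert.

Step 6
Reactants: 10 allyl 9-methyl-4-(3-methylbut-2-enyl)-3,5-dioxodec-8-enoate; 13 3-[4-(allyloxy)phenyl]-N-methoxy-N-methylpropanamide
Product: 16 allyl 9-[4-(allyloxy)phenyl]-4,6-bis(3-methylbut-2-enyl)-3,5,7-trioxononanoate, via trilithium trianion of the diketo ester 14 (not isolated), via trilithium tetrahedral hemiaminal adduct 15 (not isolated)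
Conditions: LiN(i-Pr)2 (3.2 equiv), THF, –78 → 0 °C; 13 (1.1 equiv), –78 → –20 °C; poured into cold 1 M HCl; crude 16 taken on at once
Reagents that add atoms: none
Why: Terminal C-acylation of a 3,5-diketo ester trianion by a Weinreb amide, in which the last-formed and least delocalised carbanion at C6 is the most nucleophilic site and the chelated adduct 15 keeps the future C7 carbonyl masked until the cold acid quench, so no ring closure can occur in the strongly basic medium; C4 and C6 form as epimer mixtures that step 7 erases.

Step 7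
Reactants: 16 allyl 9-[4-(allyloxy)phenyl]-4,6-bis(3-methylbut-2-enyl)-3,5,7-trioxononanoate
Product: 18 allyl 6-{2-[4-(allyloxy)phenyl]ethyl}-2,4-dihydroxy-3,5-bis(3-methylbut-2-enyl)benzoate, via cyclic aldol adduct 17 (not isolated)
Conditions: Cs2CO3 (2 equiv), THF/allyl alcohol (4:1), 0 °C → rt; then 1 M HCl
Reagents that add atoms: none
Why: Carbonate ionises only the doubly activated positions C2, C4 and C6 of the chain, and the C2 enolate adds to the C7 ketone in an intramolecular aldol addition to give 17, which loses water by E1cB and becomes aromatic when the C3 and C5 carbonyls enolise. The closest known reaction type is the base-mediated aldol cyclisation and aromatisation of 3,5,7-triketo esters to 6-substituted 2,4-dihydroxybenzoates, the laboratory counterpart of carboxyl-retaining polyketide folding. Ring A closes in a Baldwin-allowed 6-(enolendo)-exo-trig mode that creates ring bond C1–C6 (chain C2–C7). No stereocentre survives, because the labile CH centres at chain C4 and C6 and the carbinol carbon of 17 all become sp2, so the epimer and tautomer mixture of 16 converges on one arene. The step needs aldol closure to beat the Claisen closure of C6 onto the ester and an aldol from C8 onto C3: C8 is a plain ketone α-carbon that carbonate does not deprotonate, the C6 prenyl turns the Claisen product into a non-aromatisable 2-acyl-2-alkyl-1,3-dione that alkoxide cleaves back, and only the C2-to-C7 path ends in an irreversible aromatisation. Allyl alcohol as protic co-solvent speeds the proton transfers of dehydration and makes any ester exchange degenerate.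

Step 8
Reactants: 18 allyl 6-{2-[4-(allyloxy)phenyl]ethyl}-2,4-dihydroxy-3,5-bis(3-methylbut-2-enyl)benzoate
Product: 19 allyl 4-(allyloxy)-6-{2-[4-(allyloxy)phenyl]ethyl}-2-hydroxy-3,5-bis(3-methylbut-2-enyl)benzoate
Conditions: allyl bromide (1.1 equiv), K2CO3 (1.5 equiv), acetone, rt
Reagents that add atoms: allyl bromide, C=CCBr
Why: Williamson etherification that tells the two phenols apart by acidity, since K2CO3 ionises the C4 hydroxyl para to the ester while the C2 hydroxyl is held in a hydrogen bond to the ester carbonyl and stays unreactive at room temperature.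

Step 9
Reactants: 19 allyl 4-(allyloxy)-6-{2-[4-(allyloxy)phenyl]ethyl}-2-hydroxy-3,5-bis(3-methylbut-2-enyl)benzoate
Product: 20 allyl 4-(allyloxy)-6-{2-[4-(allyloxy)phenyl]ethyl}-2-methoxy-3,5-bis(3-methylbut-2-enyl)benzoate
Conditions: MeI (3 equiv), K2CO3 (3 equiv), DMF, 50 °C
Reagents that add atoms: iodomethane, CI
Why: Williamson O-methylation of the remaining chelated salicylate-type phenol, which responds to the more forcing DMF conditions once the competing C4 hydroxyl is capped, at a temperature far below that of any aryl allyl ether Claisen rearrangement.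

Step 10
Reactants: 20 allyl 4-(allyloxy)-6-{2-[4-(allyloxy)phenyl]ethyl}-2-methoxy-3,5-bis(3-methylbut-2-enyl)benzoate
Product: 21 4-hydroxy-6-[2-(4-hydroxyphenyl)ethyl]-2-methoxy-3,5-bis(3-methylbut-2-enyl)benzoic acid
Conditions: Pd(PPh3)4 (10 mol %), morpholine (10 equiv), THF, rt; then aqueous citric acid
Reagents that add atoms: none
Why: Tsuji–Trost deallylation, in which zerovalent palladium ionises the allyl ester and both aryl allyl ethers to π-allyl complexes that morpholine captures irreversibly, so the hindered acid and both phenols are freed in one neutral operation that touches neither the prenyl alkenes nor the aryl methyl ether.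

**Compound list**

1 | allyl acetoacetate | CC(=O)CC(=O)OCC=C | starting material
2 | prenyl bromide | CC(C)=CCBr | starting material
3 | dilithium dianion of allyl acetoacetate | [Li+].[Li+].C=CCOC([O-])=CC([O-])=C | intermediate
4 | allyl 7-methyl-3-oxooct-6-enoate | CC(C)=CCCC(=O)CC(=O)OCC=C | intermediate
5 | 5-methylhex-4-enoic acid | CC(C)=CCCC(=O)O | starting material
6 | 1-(5-methylhex-4-enoyl)imidazole | CC(C)=CCCC(=O)n1ccnc1 | intermediate
7 | N-methoxy-N,5-dimethylhex-4-enamide | CC(C)=CCCC(=O)N(C)OC | intermediate
8 | dilithium dianion of allyl 7-methyl-3-oxooct-6-enoate | [Li+].[Li+].C=CCOC([O-])=CC([O-])=CCC=C(C)C | intermediate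
9 | dilithium tetrahedral hemiaminal adduct of 8 and 7 | [Li+].[Li+].C=CCOC([O-])=CC(=O)C(CC=C(C)C)C([O-])(N(C)OC)CCC=C(C)C | intermediate
10 | allyl 9-methyl-4-(3-methylbut-2-enyl)-3,5-dioxodec-8-enoate (racemic, keto–enol mixture) | C=CCOC(=O)CC(=O)C(CC=C(C)C)C(=O)CCC=C(C)C | intermediate
11 | 3-(4-hydroxyphenyl)propanoic acid | O=C(O)CCc1ccc(O)cc1 | starting material
12 | allyl 3-[4-(allyloxy)phenyl]propanoate | C=CCOC(=O)CCc1ccc(OCC=C)cc1 | intermediate
13 | 3-[4-(allyloxy)phenyl]-N-methoxy-N-methylpropanamide | C=CCOc1ccc(CCC(=O)N(C)OC)cc1 | intermediate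
14 | trilithium trianion of 10 | [Li+].[Li+].[Li+].C=CCOC([O-])=CC([O-])=C(CC=C(C)C)C([O-])=CCC=C(C)C | intermediate
15 | trilithium tetrahedral hemiaminal adduct of 14 and 13 | [Li+].[Li+].[Li+].C=CCOC([O-])=CC([O-])=C(CC=C(C)C)C(=O)C(CC=C(C)C)C([O-])(N(C)OC)CCc1ccc(OCC=C)cc1 | intermediate
16 | allyl 9-[4-(allyloxy)phenyl]-4,6-bis(3-methylbut-2-enyl)-3,5,7-trioxononanoate (epimer and keto–enol mixture) | C=CCOC(=O)CC(=O)C(CC=C(C)C)C(=O)C(CC=C(C)C)C(=O)CCc1ccc(OCC=C)cc1 | intermediate
17 | allyl 2-{2-[4-(allyloxy)phenyl]ethyl}-2-hydroxy-3,5-bis(3-methylbut-2-enyl)-4,6-dioxocyclohexane-1-carboxylate (stereoisomer mixture) | C=CCOC(=O)C1C(=O)C(CC=C(C)C)C(=O)C(CC=C(C)C)C1(O)CCc1ccc(OCC=C)cc1 | intermediate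
18 | allyl 6-{2-[4-(allyloxy)phenyl]ethyl}-2,4-dihydroxy-3,5-bis(3-methylbut-2-enyl)benzoate | C=CCOC(=O)c1c(O)c(CC=C(C)C)c(O)c(CC=C(C)C)c1CCc1ccc(OCC=C)cc1 | intermediate
19 | allyl 4-(allyloxy)-6-{2-[4-(allyloxy)phenyl]ethyl}-2-hydroxy-3,5-bis(3-methylbut-2-enyl)benzoate | C=CCOC(=O)c1c(O)c(CC=C(C)C)c(OCC=C)c(CC=C(C)C)c1CCc1ccc(OCC=C)cc1 | intermediate
20 | allyl 4-(allyloxy)-6-{2-[4-(allyloxy)phenyl]ethyl}-2-methoxy-3,5-bis(3-methylbut-2-enyl)benzoate | C=CCOC(=O)c1c(OC)c(CC=C(C)C)c(OCC=C)c(CC=C(C)C)c1CCc1ccc(OCC=C)cc1 | intermediate
21 | 4-hydroxy-6-[2-(4-hydroxyphenyl)ethyl]-2-methoxy-3,5-bis(3-methylbut-2-enyl)benzoic acid | COc1c(CC=C(C)C)c(O)c(CC=C(C)C)c(CCc2ccc(O)cc2)c1C(=O)O | target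

**Count and risks**

Total step count: 10. Longest linear sequence: 7 steps (steps 1, 3, 6, 7, 8, 9, 10).

Steps most likely to fail:

1. **Step 6.** The third deprotonation of the branched diketo ester may stay incomplete, and proton transfer from the amide to the polyanion may outrun addition, so that material returns unchanged or acylation lands on C2. The fallback sets out from 10 and comes back at 18. Compound 10 is lactonised with DBU in toluene at 80 °C to 4-hydroxy-5-(3-methylbut-2-enyl)-6-(4-methylpent-3-enyl)-2H-pyran-2-one F1. This pyranone has only two acidic sites (the hydroxyl and the CH2 on C6), so two equivalents of LiN(i-Pr)2 suffice and the carbanion is acylated by 13 to give 6-{1-[4-(allyloxy)phenyl]-7-methyl-3-oxooct-6-en-4-yl}-4-hydroxy-5-(3-methylbut-2-enyl)-2H-pyran-2-one F2. Warming F2 with KOCH2CH=CH2 (from KH and allyl alcohol) in allyl alcohol opens the lactone to the enolate of 16, which closes and aromatises in the same pot to 18.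

2. **Step 7.** The branch at C6 may slow attack on the C7 carbonyl enough for lactonisation of the C5 enol onto the ester, or alkoxide-induced retro-Claisen cleavage of the chain, to overtake ring closure. The fallback sets out from 4 (through its dianion 8) and 13 and comes back at 18; it closes the ring without the C6 branch and adds that prenyl afterwards. Dianion 8 is acylated with N-methoxy-N-methylacetamide to allyl 4-(3-methylbut-2-enyl)-3,5-dioxohexanoate F3. The trianion of F3 is acylated with 13 to allyl 9-[4-(allyloxy)phenyl]-4-(3-methylbut-2-enyl)-3,5,7-trioxononanoate F4. Cs2CO3 in THF/allyl alcohol then gives allyl 6-{2-[4-(allyloxy)phenyl]ethyl}-2,4-dihydroxy-3-(3-methylbut-2-enyl)benzoate F5. The sodium phenoxide of F5 (NaH, toluene) is C-alkylated by prenyl bromide 2 at C5, the only unsubstituted position of ring A, which gives 18.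

3. **Step 3.** Addition of the secondary γ-carbanion of 8 to the amide may be slow, so that enolisation of 7 or the Carroll shift of the allyl ester competes. The fallback sets out from 1 (through its dianion 3) and 7 and comes back at 10; it reverses the order of acylation and prenylation. The unbranched dianion 3 is acylated by 7 to allyl 9-methyl-3,5-dioxodec-8-enoate F6. The monoanion of F6 (K2CO3, acetone), which is centred on C4 between the two ketones, is then alkylated with prenyl bromide 2 to give 10.

**Further compounds**

F1 | step 6 | 4-hydroxy-5-(3-methylbut-2-enyl)-6-(4-methylpent-3-enyl)-2H-pyran-2-one | O=C1C=C(O)C(CC=C(C)C)=C(CCC=C(C)C)O1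
F2 | step 6 | 6-{1-[4-(allyloxy)phenyl]-7-methyl-3-oxooct-6-en-4-yl}-4-hydroxy-5-(3-methylbut-2-enyl)-2H-pyran-2-one | O=C1C=C(O)C(CC=C(C)C)=C(C(CC=C(C)C)C(=O)CCc2ccc(OCC=C)cc2)O1
F3 | step 7 | allyl 4-(3-methylbut-2-enyl)-3,5-dioxohexanoate | C=CCOC(=O)CC(=O)C(CC=C(C)C)C(C)=O
F4 | step 7 | allyl 9-[4-(allyloxy)phenyl]-4-(3-methylbut-2-enyl)-3,5,7-trioxononanoate | C=CCOC(=O)CC(=O)C(CC=C(C)C)C(=O)CC(=O)CCc1ccc(OCC=C)cc1
F5 | step 7 | allyl 6-{2-[4-(allyloxy)phenyl]ethyl}-2,4-dihydroxy-3-(3-methylbut-2-enyl)benzoate | C=CCOC(=O)c1c(O)c(CC=C(C)C)c(O)cc1CCc1ccc(OCC=C)cc1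
F6 | step 3 | allyl 9-methyl-3,5-dioxodec-8-enoate | C=CCOC(=O)CC(=O)CC(=O)CCC=C(C)C
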